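In a one-step world what is made stays made, so a reading of product is a count of events; here Z is a stop on the way, and you have to follow one molecule of it.

    E + X.Z → E.X.Z (k1 = 4.6 × 10⁻⁵ L mol⁻¹ s⁻¹)
    E → Z (k2 = 6.0 × 10⁻⁵ s⁻¹)
    X + Z → X.Z (k3 = 0.0025 L mol⁻¹ s⁻¹)
    Z + D → Z.D (k4 = 8.4 × 10⁻⁵ L mol⁻¹ s⁻¹)
all flasks: E 0.20 M; D 0.0600 M

| run | X | remark | time |
|---|---|---|---|
| green | 0.900 equiv | a single well-mixed tank run continuously and read at steady state, 30.0 h in it on average |  |
| teal | 0.900 equiv (fed, over 6.00 h) | a stirred flask in which X is dosed at a steady rate over 6.00 h without added volume, worked up at 6.0 h | 6.0 h |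
| grey | 0.900 equiv | one stirred flow tank at steady state, fed with the mixture as stated, mean residence time 6.0 h |  |
| violet | 0.900 equiv | everything together in a closed stirred flask, run for 6.0 h | 6.0 h |
- in percentages every species weighs as the E in it: one E.X.Z counts as two
- the stated concentrations are those of everything mixed, before any reaction; amounts are the same in each set-up
- the feed brings no volume worth counting
- run time (teal): 6.0 h
1. the set-up with the highest amount of Z at the outlet or at the end, in percent of the E put in ("none" if the first two lie within 2 percentage points) (green / teal / grey / violet / none)
2. amount of Z at the outlet or at the end, in percent of the E put in, green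
3. amount of Z at the outlet or at the end, in percent of the E put in, teal
4. amount of Z at the outlet or at the end, in percent of the E put in, grey
5. amount of Z at the outlet or at the end, in percent of the E put in, violet

A Z in violet faces a fork: it meets X or it meets D. Its half-life against X at the charged amounts is 0.43 h, against D 38 h, so I drop the D branch. I also drop the step from E + X.Z: even with the whole charge of X standing as X.Z, it takes E at 8.28 × 10⁻⁶ s⁻¹, slower than the 6.0 × 10⁻⁵ s⁻¹ of the way to Z.

What stands is making rate times lifetime (the quasi-steady state of an intermediate). You need one number, k2/k3, the balance constant 0.0240 M: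

Z = balance constant × E / X

E left in violet at the end, reckoned by first-order loss to Z: 0.0547 M.

First way: suppose each lost E has already taken its X. Then X stands at 0.0347 M and Z at 0.0378 M, or 18.9 % of the E put in.

Second way: keep the ledger. A Z still standing has taken no X, so X is 0.0347 M plus Z. Solved with the balance:

Z = 0.0228 M, or 11.4 %; X = 0.0575 M

The two part, and the first way cheats: it charges the standing Z for X that Z has not used. At the second way's X, a Z lives 1.93 h, within the 6.0 h, and 96.6 % of them go to X. So I commit to 11.4 % for violet.

Teal ends with the same charges and the same ledger, so the balance points to the same figure. But its Z was made while less X had gone in, so I expect a teal reading over that figure. The tanks I leave unreckoned.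

The forecast gave green 6.6 %, teal 15 %, grey 9.05 % and violet 10.4 %, lower than my figure, and named teal best, saying "Dosing keeps X low early".

The simulation gives green 6.57 %, teal 15.5 %, grey 9.06 % and violet 10.5 %, with teal best.

Violet at the end holds E 25.7 % and X 33.4 % of its charge, and the balance constant on these gives 10.3 %. At that moment Z in violet is made at 0.944 times the rate it is used, so it is close to balance, yet violet is not at rest. At 60.0 h violet holds Z 1.08 %, E 0 %, X 0.820 % of its charge, X.Z 84.1 % and E.X.Z 10.4 %. Teal's Z goes from 15.5 % to 1.07 % over the same stretch.

With 3.60 equiv of X in a flask otherwise like violet, the same reckoning takes E at 0.0547 M and X at 0.575 M, so the balance constant gives 0.002285 M, or 1.14 %, and the ledger's Z is far below that X. That flask gives 1.09 %.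

The numbers are made up; the run is a simulation.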